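In ring B the oxygens on C6 and C9 stand in a 1,4-relationship across the C7–C8 bond; at the ketone oxidation level C7 and C8 are the α-carbons of two carbonyl groups, so this bond can be made by joining two enolates under oxidation. The route therefore rests on disconnecting C7–C8. The precursor is a ring-A cyclohexane (C1–C5, C10) with an acetyl group (C9, C8) on quaternary C10 and a trans isovaleryl group (C6, C7) on C5, C4 masked as a dioxolane and O1 silylated. One operation forms C7–C8, closes ring B as the 6,9-dione and sets C7; C1, C5 and C10 are fixed before it, C6, C9, C4 and the orthoester after it.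

Key step: step 11

Conventions and remarks on the chemistry
- Numbering is that of the target: ring A = C1–C2–C3–C4–C5–C10, ring B = C5–C6–C7–C8–C9–C10. C10 carries the methyl group, C4 carries C15, C7 the isopropyl group. α is the face of the C10 methyl group, β the other face. In the target O1, O9, C15 and the isopropyl group are α; O4, O6 and H5 are β.
- Structure check: C1, C5, C7 and C10 carry the same configuration in 16, 18 and 27. The orthoester carbon of 27 has the only configuration the cage allows. No descriptor needed changing.
- Assumption for step 1: the cycloaddition is taken as endo for the catalyst-bound formyl group (OSiMe3 cis to CHO). C1 is reset through ketone 7, so either C1 epimer of 3 would serve.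
- Assumption for step 1: the catalyst antipode must expose the re face of the formyl-bearing alkene carbon of 1 (CHO > C=C > CH3). The accepted binding model for α-substituted enals is taken to assign this to the (S)-prolinol-derived catalyst. The (R)-antipode is equally accessible should the first adduct belong to the other series.
- C9 is formed in step 2 as a mixture of epimers and is oxidised in step 10. It is left undefined in 4–6, 8–12, 14 and 15.
- C5–H lies between two carbonyl groups only in 10 and 11. These are handled without base and carried on without delay.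
- Precursor design: the diketone is not deprotonated to a free bis-enolate. It is trapped in the flask as the bis(silyl enol ether), which fixes C7 (not C5) as the enol carbon and shuts off the aldol reaction of a mono-enolate with the other ketone.

Step 1
Reactants: 1 ethyl (E)-3-formylbut-2-enoate; 2 (E)-1-(trimethylsiloxy)buta-1,3-diene
Product: 3 cyclohexene aldehyde ester (C5 α-CO2Et; C10 α-CH3 and β-CHO; C1 β-OSiMe3; C2=C3)
Conditions: (S)-3,3-diphenyl-1-(o-tolyl)tetrahydro-1H,3H-pyrrolo[1,2-c][1,3,2]oxazaborole + Tf2NH (20 mol%), 2 (2 equiv), CH2Cl2, −78 °C; Et3N quench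
Reagents that add atoms: none
Why: Oxazaborolidinium-catalysed enantioselective Diels–Alder reaction in which the coordinated formyl group is the controlling acceptor, so the nucleophilic CH2 terminus of the diene bonds to C5 and the oxygenated terminus to C10, the E-alkene fixes CHO and CO2Et trans, the shielded catalyst face sets C10 and C5 together, and formyl-endo approach places OSiMe3 cis to CHO.

Step 2
Reactants: 3
Product: 6 hydroxy lactone (trans-fused γ-lactone C5–C6(=O)–O–C9H(CH3)–C10; 1β-OH; C2=C3), via hydroxy ester 4 (not isolated), via silyl lactone 5 (not isolated)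
Conditions: MeMgBr (1.1 equiv), THF, −78 °C to rt; then 1 M HCl, THF, rt
Reagents that add atoms: methylmagnesium bromide, C[Mg]Br
Why: Grignard addition is selective for the aldehyde over the ester at −78 °C, the C9 alkoxide then lactonises onto the trans C5 ester on warming, and the acidic work-up removes the trimethylsilyl group; the new C9 centre is of no consequence.

Step 3
Reactants: 6
Product: 7 enone lactone (C1 ketone conjugated with C2=C3)
Conditions: Dess–Martin periodinane, CH2Cl2, rt
Reagents that add atoms: none
Why: Dess–Martin oxidation of the secondary allylic alcohol is compatible with the lactone and erases the C1 centre so that it can be reset.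

Step 4
Reactants: 7
Product: 8 allylic alcohol (1α-OH, cis to the C10 methyl group)
Conditions: NaBH4, CeCl3·7H2O, MeOH, −78 °C
Reagents that add atoms: none
Why: Luche 1,2-reduction in which the trans-fused lactone holds the C10 methyl group pseudo-axial next to the carbonyl, so hydride enters C1 from the β face and the hydroxyl ends up α; the lactone is inert under these conditions.

Step 5
Reactants: 8
Product: 9 silyl ether (1α-OTBS)
Conditions: TBSOTf, 2,6-lutidine, CH2Cl2, 0 °C
Reagents that add atoms: tert-butyldimethylsilyl trifluoromethanesulfonate, CC(C)(C)[Si](C)(C)OS(=O)(=O)C(F)(F)F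
Why: Silylation with the silyl triflate overcomes the hindrance of the neopentyl-type secondary alcohol and installs a group that lasts until the final step.

Step 6
Reactants: 9
Product: 10 enone (C4 ketone conjugated with C2=C3; 1α-OTBS)
Conditions: CrO3, 3,5-dimethylpyrazole, CH2Cl2, −20 °C
Reagents that add atoms: chromium trioxide, O=[Cr](=O)=O
Why: Allylic C–H oxidation with the chromium trioxide–pyrazole complex converts the only allylic methylene (C4) into the ketone, the other allylic position (C1–H) being shielded by the silyl ether and quaternary C10.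

Step 7
Reactants: 10
Product: 11 keto lactone (C4 ketone; ring A saturated)
Conditions: H2 (1 atm), 10% Pd/C, EtOAc, rt
Reagents that add atoms: none
Why: Catalytic hydrogenation of the enone C=C under neutral conditions leaves ketone, lactone and silyl ether untouched and creates no stereocentre.

Step 8
Reactants: 11
Product: 12 ketal lactone (C4 dioxolane)
Conditions: Me3SiOCH2CH2OSiMe3, Me3SiOTf (cat.), CH2Cl2, −78 to −20 °C
Reagents that add atoms: 1,2-bis(trimethylsilyloxy)ethane, C[Si](C)(C)OCCO[Si](C)(C)C
Why: Aprotic silyl-transfer ketalisation runs at low temperature, tolerates the TBS ether and the lactone, and masks the C4 ketone before C5–H can epimerise.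

Step 9
Reactants: 12; 13 isobutyllithium
Product: 15 hydroxy ketone (C5 isovaleryl; C9 carbinol), via lactol 14 (not isolated)
Conditions: (CH3)2CHCH2Li (1.1 equiv), THF, −78 °C; then aq NH4Cl
Reagents that add atoms: none
Why: Addition of one equivalent of an alkyllithium to a γ-lactone stops at the lithium lactolate at −78 °C, which on protonation gives the lactol in equilibrium with the γ-hydroxy ketone, C5 being untouched.

Step 10
Reactants: 15
Product: 16 ring-A diketone (C10 acetyl; C5 isovaleryl trans to it; C4 dioxolane; 1α-OTBS)
Conditions: Dess–Martin periodinane, pyridine, CH2Cl2, rt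
Reagents that add atoms: none
Why: Dess–Martin oxidation of the C9 carbinol, drawn from the lactol through its open-chain tautomer, gives the methyl ketone under buffered conditions that spare ketal and silyl ether.

Step 11
Reactants: 16
Product: 18 trans-decalin-6,9-dione (7α-isopropyl; C4 dioxolane; 1α-OTBS), via bis(trimethylsilyl enol ether) 17 (not isolated)
Conditions: LiN(iPr)2 (2.5 equiv), Me3SiCl (5 equiv), THF, −78 °C; solvent exchange; (NH4)2Ce(NO3)6 (2.2 equiv), NaHCO3, MeCN (0.01 M), −30 to 0 °C; then DBU (cat.), CH2Cl2, rt
Reagents that add atoms: none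
Why: Kinetic deprotonation in the presence of Me3SiCl traps the C8 (methyl) and C7 (methylene) enolates as silyl enol ethers before either can attack the other carbonyl, the C5 methine being shielded by quaternary C10 and the C4 ketal. Single-electron oxidation by tetravalent cerium then turns the more electron-rich C6=C7 enol ether into an α-keto radical cation at C7, which adds to the unsubstituted C8 terminus of the second enol ether, and a second oxidation with loss of both silyl groups gives the 1,4-diketone. The closest known reaction type is the oxidative coupling of two silyl enol ethers, or of ketone dienolates with divalent copper or trivalent iron, to 1,4-diketones, run here intramolecularly. Ring B closes in the 6-endo-trig mode, attack at C8 being preferred over 5-exo attack at C9 because it leaves the oxygen-stabilised radical at C9 instead of a primary one. The new stereocentre C7 is set by a chair-like transition state with the isopropyl group pseudo-equatorial and is secured by thermodynamics, since C7–H stays α to the C6 ketone and the DBU treatment funnels any axial epimer to the equatorial one, while the trans relation already present at C5 and C10 gives the trans ring fusion. The step needs C7 over C5 regioselectivity and ring closure over intermolecular coupling, which the steric bias of the substrate and high dilution secure.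

Step 12
Reactants: 18
Product: 19 diol (6β-OH and 9α-OH, both equatorial)
Conditions: Li, NH3 (l), THF, MeOH, −78 to −33 °C; then NH4Cl
Reagents that add atoms: none
Why: Dissolving-metal reduction of both ketones is thermodynamically controlled and gives the equatorial alcohols at C9 (α) and C6 (β), whereas a hydride reagent would attack C6 from the equatorial side and give the axial alcohol; ketal and silyl ether are stable to lithium in ammonia.

Step 13
Reactants: 19
Product: 20 dihydroxy ketone (C4 ketone; 6β-OH; 9α-OH)
Conditions: PPTS, acetone/H2O (10:1), 60 °C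
Reagents that add atoms: water, O
Why: Mild acid-catalysed hydrolysis of the dioxolane frees the C4 ketone without cleaving the hindered secondary TBS ether or dehydrating the β-hydroxy ketone.

Step 14
Reactants: 20
Product: 21 exocyclic alkene (C4=C15H2)
Conditions: Zn, CH2Br2, TiCl4, THF/CH2Cl2, 0 °C to rt
Reagents that add atoms: dibromomethane, BrCBr
Why: Takai–Lombardo methylenation is non-basic, so the β-hydroxy ketone cannot undergo retro-aldol cleavage or C5 epimerisation, and the reagent tolerates free hydroxyl groups and hindered ketones.

Step 15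
Reactants: 21
Product: 22 tetraol (4β-OH equatorial; C15H2OH α, axial)
Conditions: OsO4 (cat.), NMO, acetone/H2O, rt
Reagents that add atoms: N-methylmorpholine N-oxide, C[N+]1([O-])CCOCC1; water, O
Why: Upjohn dihydroxylation in which the axial C10 methyl group blocks the α face of the exocyclic alkene, so OsO4 adds from the β face and places O4 equatorial (β) and C15 axial (α).

Step 16
Reactants: 23 cinnamonitrile
Product: 25 trimethyl orthocinnamate, via imidate hydrochloride 24 (not isolated)
Conditions: HCl (g), MeOH (1.1 equiv), Et2O, 0 °C; then MeOH, hexane, rt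
Reagents that add atoms: methanol, CO
Why: Pinner reaction in which methanol adds to the protonated nitrile to give the imidate salt, whose alcoholysis replaces nitrogen by two further methoxy groups with loss of ammonium chloride.

Step 17
Reactants: 22; 25
Product: 26 orthoester (O4, O6 and O15 on one carbon; 1α-OTBS; 9α-OH free)
Conditions: 25 (1.5 equiv), PPTS (cat.), CH2Cl2, 4 Å MS, rt
Reagents that add atoms: none
Why: Acid-catalysed orthoester exchange in which the 15-OH, the 4β-OH and the peri-related 6β-OH lie within reach of one carbon, so three exchanges with loss of methanol close the trioxabicyclo[3.2.1]octane cage, whose bridgehead orthoester carbon can adopt only one configuration; the lone 9α-OH cannot form a cyclic orthoester and O1 is protected.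

Step 18
Reactants: 26
Product: 27 target CNP0252898.1
Conditions: Bu4NF, THF, rt to 40 °C
Reagents that add atoms: none
Why: Fluoride-mediated desilylation frees the 1α-hydroxyl under basic conditions to which the acid-labile orthoester is inert.

Compound list
1 | ethyl (E)-3-formylbut-2-enoate | CCOC(=O)/C=C(\C)C=O | starting material
2 | (E)-1-(trimethylsiloxy)buta-1,3-diene | C=C/C=C/O[Si](C)(C)C | starting material
3 | cyclohexene aldehyde ester (5α-CO2Et, 10α-CH3, 10β-CHO, 1β-OSiMe3, C2=C3) | CCOC(=O)[C@@H]1CC=C[C@@H](O[Si](C)(C)C)[C@@]1(C)C=O | intermediate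
4 | hydroxy ester (C9 carbinol, present as its bromomagnesium alkoxide; 1β-OSiMe3) | CCOC(=O)[C@@H]1CC=C[C@@H](O[Si](C)(C)C)[C@@]1(C)C(C)O | intermediate
5 | silyl lactone (trans-fused γ-lactone; 1β-OSiMe3) | O=C2[C@@H]1CC=C[C@@H](O[Si](C)(C)C)[C@@]1(C)C(C)O2 | intermediate
6 | hydroxy lactone (trans-fused γ-lactone; 1β-OH; C2=C3) | O=C2[C@@H]1CC=C[C@@H](O)[C@@]1(C)C(C)O2 | intermediate
7 | enone lactone (C1 ketone, C2=C3) | O=C2[C@@H]1CC=CC(=O)[C@@]1(C)C(C)O2 | intermediate
8 | allylic alcohol (1α-OH) | O=C2[C@@H]1CC=C[C@H](O)[C@@]1(C)C(C)O2 | intermediate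
9 | silyl ether (1α-OTBS) | O=C2[C@@H]1CC=C[C@H](O[Si](C)(C)C(C)(C)C)[C@@]1(C)C(C)O2 | intermediate
10 | enone (C4 ketone, C2=C3, 1α-OTBS) | O=C2[C@@H]1C(=O)C=C[C@H](O[Si](C)(C)C(C)(C)C)[C@@]1(C)C(C)O2 | intermediate
11 | keto lactone (C4 ketone, 1α-OTBS) | O=C2[C@@H]1C(=O)CC[C@H](O[Si](C)(C)C(C)(C)C)[C@@]1(C)C(C)O2 | intermediate
12 | ketal lactone (C4 dioxolane, 1α-OTBS) | O=C2[C@@H]1C3(OCCO3)CC[C@H](O[Si](C)(C)C(C)(C)C)[C@@]1(C)C(C)O2 | intermediate
13 | isobutyllithium | [Li]CC(C)C | starting material
14 | lactol (cyclic hemiketal at C6 carrying the isobutyl group) | OC2(CC(C)C)[C@@H]1C3(OCCO3)CC[C@H](O[Si](C)(C)C(C)(C)C)[C@@]1(C)C(C)O2 | intermediate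
15 | hydroxy ketone (5α-isovaleryl, C9 carbinol on C10) | CC(C)CC(=O)[C@@H]1C2(OCCO2)CC[C@H](O[Si](C)(C)C(C)(C)C)[C@@]1(C)C(C)O | intermediate
16 | ring-A diketone (10β-acetyl, 10α-CH3, 5α-isovaleryl, C4 dioxolane, 1α-OTBS) | CC(C)CC(=O)[C@@H]1C2(OCCO2)CC[C@H](O[Si](C)(C)C(C)(C)C)[C@@]1(C)C(C)=O | intermediate
17 | bis(trimethylsilyl enol ether) of 16 (C8=C9 and (Z)-C6=C7) | CC(C)/C=C(\O[Si](C)(C)C)[C@@H]1C2(OCCO2)CC[C@H](O[Si](C)(C)C(C)(C)C)[C@@]1(C)C(=C)O[Si](C)(C)C | intermediate
18 | trans-decalin-6,9-dione (7α-isopropyl, C4 dioxolane, 1α-OTBS) | CC(C)[C@H]1CC(=O)[C@@]2(C)[C@H](C1=O)C3(OCCO3)CC[C@@H]2O[Si](C)(C)C(C)(C)C | intermediate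
19 | diol (6β-OH, 9α-OH, C4 dioxolane, 1α-OTBS) | CC(C)[C@H]1C[C@@H](O)[C@@]2(C)[C@H]([C@@H]1O)C3(OCCO3)CC[C@@H]2O[Si](C)(C)C(C)(C)C | intermediate
20 | dihydroxy ketone (C4 ketone, 6β-OH, 9α-OH, 1α-OTBS) | CC(C)[C@H]1C[C@@H](O)[C@@]2(C)[C@H]([C@@H]1O)C(=O)CC[C@@H]2O[Si](C)(C)C(C)(C)C | intermediate
21 | exocyclic alkene (C4=C15H2, 6β-OH, 9α-OH, 1α-OTBS) | CC(C)[C@H]1C[C@@H](O)[C@@]2(C)[C@H]([C@@H]1O)C(=C)CC[C@@H]2O[Si](C)(C)C(C)(C)C | intermediate
22 | tetraol (4β-OH, 15-OH, 6β-OH, 9α-OH, 1α-OTBS) | CC(C)[C@H]1C[C@@H](O)[C@@]2(C)[C@H]([C@@H]1O)[C@](O)(CO)CC[C@@H]2O[Si](C)(C)C(C)(C)C | intermediate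
23 | (E)-cinnamonitrile | N#C/C=C/c1ccccc1 | starting material
24 | methyl (E)-cinnamimidate hydrochloride | COC(=[NH2+])/C=C/c1ccccc1.[Cl-] | intermediate
25 | trimethyl (E)-orthocinnamate | COC(OC)(OC)/C=C/c1ccccc1 | intermediate
26 | 4β,6β,15-orthocinnamate with 1α-OTBS and 9α-OH | CC(C)[C@H]1C[C@@H](O)[C@@]2(C)[C@@H]3[C@@H]1O[C@]1(/C=C/c4ccccc4)OC[C@@]3(CC[C@@H]2O[Si](C)(C)C(C)(C)C)O1 | intermediate
27 | CNP0252898.1 (1α,9α-diol 4β,6β,15-orthocinnamate) | CC(C)[C@H]1C[C@@H](O)[C@@]2(C)[C@@H]3[C@@H]1O[C@]1(/C=C/c4ccccc4)OC[C@@]3(CC[C@@H]2O)O1 | target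

Total step count: 18. Longest linear sequence: 17 (steps 1–15, 17, 18); step 16 is a one-step side branch.

Steps most likely to fail

Step 11. The C7 radical cation may be intercepted by nitrate, lose its silyl group or be reduced back before it reaches C8, or the congestion around C5 may keep the two enol ethers apart, so that diketone is returned or α-oxygenated. The fallback closes the same bond by a two-electron path. From 16, inverse addition to LiN(iPr)2 (2.2 equiv, THF, −78 °C) would give the dilithium bis-enolate F1. One equivalent of I2 would iodinate the unhindered C8 terminus to give the iodo ketone enolate F2. Its remaining C7 enolate would displace iodide in an intramolecular SN2 reaction at the primary α-keto carbon, and after the same DBU equilibration the route is rejoined at 18.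

Step 6. Hydrogen abstraction may occur at C1–H with loss of the silyl ether, or oxidation may proceed with allylic transposition, in place of clean oxidation at C4. The fallback delivers oxygen to C4 by cycloaddition of singlet oxygen. From enone 7, Me3SiOTf and Et3N would give the 2-silyloxy-1,3-diene F3; only γ-deprotonation at C4 is possible because C10 is quaternary. Photooxygenation (O2, hν, tetraphenylporphyrin, CH2Cl2, −78 °C) followed by PPh3 would add oxygen across C1 and C4 and collapse to the γ-hydroxy enone F4. Luche reduction would give the ene-diol F5 with the 1α-hydroxyl, as in step 4. TEMPO with PhI(OAc)2 would oxidise the less hindered C4 carbinol and leave the neopentyl C1 hydroxyl, giving the hydroxy enone F6. TBSOTf and 2,6-lutidine would then rejoin the route at 10.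

Step 14. Methylenation of the hindered C4 carbonyl may stall, with material held back as titanium alkoxides of the free diol. The fallback is addition followed by elimination. From 20, Me3SiCH2Li with CeCl3 (THF, −78 °C) would add to the ketone to give the β-hydroxysilane F7. KH in THF would then bring about Peterson elimination and rejoin the route at 21.

Further compounds
F1 | step 11 | dilithium bis-enolate of 16 (C8 and (Z)-C7 enolates) | CC(C)/C=C(\O[Li])[C@@H]1C2(OCCO2)CC[C@H](O[Si](C)(C)C(C)(C)C)[C@@]1(C)C(=C)O[Li]
F2 | step 11 | C8-iodo ketone as its C7 lithium enolate | CC(C)/C=C(\O[Li])[C@@H]1C2(OCCO2)CC[C@H](O[Si](C)(C)C(C)(C)C)[C@@]1(C)C(=O)CI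
F3 | step 6 | 2-silyloxy-1,3-diene lactone (C1(OSiMe3)=C2, C3=C4) | O=C2[C@@H]1C=CC=C(O[Si](C)(C)C)[C@@]1(C)C(C)O2
F4 | step 6 | γ-hydroxy enone lactone (C1 ketone, C2=C3, C4 carbinol) | O=C2[C@@H]1C(O)C=CC(=O)[C@@]1(C)C(C)O2
F5 | step 6 | ene-diol lactone (1α-OH, C4 carbinol, C2=C3) | O=C2[C@@H]1C(O)C=C[C@H](O)[C@@]1(C)C(C)O2
F6 | step 6 | hydroxy enone lactone (C4 ketone, C2=C3, 1α-OH) | O=C2[C@@H]1C(=O)C=C[C@H](O)[C@@]1(C)C(C)O2
F7 | step 14 | β-hydroxysilane (C4 carbinol carrying CH2SiMe3) | CC(C)[C@H]1C[C@@H](O)[C@@]2(C)[C@H]([C@@H]1O)C(O)(C[Si](C)(C)C)CC[C@@H]2O[Si](C)(C)C(C)(C)C
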